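**Retrosynthetic overview**
- The δ-lactone is made last: lactol oxidation, preceded by a catalyst-controlled anti carbonyl-ene reaction between a prenyl group and 3-methyl-2-oxobutanal (C5'–C6' bond, isopropenyl group).
- The spiro carbon (formyl plus prenyl) comes from a stereospecific Lewis-acid epoxy-ketone ring contraction (1,2-acyl shift) of a cyclohexenone epoxide; this turns a six-membered ring into the cyclopentanone.
- The 3-prenyl enone comes from prenyl 1,2-addition and oxidative 1,3-transposition on a bicyclic enone lactone.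
- Key step: a rhodium-catalysed enantioselective conjugate isopropenylation desymmetrises mirror-symmetric 4-cyano-4-methylcyclohexadienone; hydrative lactonisation then closes the γ-lactone (first ring).
- The dienone comes from allylic oxidation of the Birch reductive-methylation product of benzonitrile. Ring order: γ-lactone, cyclopentanone (by contraction), δ-lactone.

Assumption: activated barium metal is prepared separately (BaI2 reduced with lithium biphenylide), and 3-methyl-2-oxobutanal is made in the route because its commercial supply is unreliable.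

**Step 1**
Reactants: 1 benzonitrile
Product: 3 1-methylcyclohexa-2,5-diene-1-carbonitrile, via lithiated dienyl nitrile 2 (not isolated)
Conditions: Li (2.1 equiv), t-BuOH (1.0 equiv), NH3(l)/THF, −78 °C; then MeI (3 equiv), −78 °C to rt
Reagents that add atoms: iodomethane, [CH3]I
Why: Birch reductive alkylation, in which two-electron reduction of the arene and protonation para to the nitrile by t-BuOH leave the nitrile-stabilised cyclohexadienyl anion 2 that is methylated at the ipso carbon, and the product keeps a mirror plane so no stereocentre arises.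

**Step 2**
Reactants: 3 1-methylcyclohexa-2,5-diene-1-carbonitrile
Product: 4 1-methyl-4-oxocyclohexa-2,5-diene-1-carbonitrile
Conditions: Rh2(cap)4 (1 mol %, cap = caprolactamate), t-BuOOH (70% aq, 5 equiv), K2CO3 (0.5 equiv), CH2Cl2, rt
Reagents that add atoms: tert-butyl hydroperoxide, CC(C)(C)OO
Why: Dirhodium-catalysed allylic C–H oxidation with t-BuOOH converts the doubly allylic CH2 into the carbonyl of a cross-conjugated dienone that cannot aromatise because C1 is quaternary, and the mirror plane is retained.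

**Step 3**
Reactants: 4 1-methyl-4-oxocyclohexa-2,5-diene-1-carbonitrile; 5 potassium trifluoro(prop-1-en-2-yl)borate
Product: 7 (3aR,7aS)-3,3,7a-trimethyl-3a,4-dihydro-2-benzofuran-1,5(3H,7aH)-dione, via conjugate adduct 6 (not isolated)
Conditions: [Rh(cod)2]PF6 (3 mol %), (S)-BINAP (3.3 mol %), toluene/H2O 4:1, 100 °C; then aq H2SO4 (to 4 M), dioxane, 70 °C
Reagents that add atoms: water, O
Why: Hayashi–Miyaura rhodium-catalysed asymmetric conjugate addition used as a desymmetrisation, in which the (S)-BINAP–Rh–isopropenyl species selects one of the two enantiotopic enone arms with the facial sense known for cyclohexenone and adds syn to the small linear nitrile rather than the methyl group, which sets both stereocentres of 6 at once, after which aqueous acid hydrates the isopropenyl group to the tertiary carbinol that attacks the cis nitrile (intramolecular Pinner reaction) and hydrolyses to the cis-fused γ-lactone.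

**Step 4**
Reactants: 7 (3aR,7aS)-3,3,7a-trimethyl-3a,4-dihydro-2-benzofuran-1,5(3H,7aH)-dione; 8 1-chloro-3-methylbut-2-ene (prenyl chloride)
Product: 9 (3aR,7aS)-5-hydroxy-3,3,7a-trimethyl-5-(3-methylbut-2-en-1-yl)-3a,4,5,7a-tetrahydro-2-benzofuran-1(3H)-one (C5 epimers)
Conditions: 8, activated Ba (1.2 equiv), THF, −78 °C; then 7, −78 °C; H2O
Reagents that add atoms: none
Why: Yamamoto α-selective allylation, in which prenylbarium chloride adds 1,2 to the enone carbonyl through its unsubstituted CH2 terminus at −78 °C and leaves the hindered lactone alone, and the new carbinol centre need not be controlled because the next step erases it.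

**Step 5**
Reactants: 9 (3aR,7aS)-5-hydroxy-3,3,7a-trimethyl-5-(3-methylbut-2-en-1-yl)-3a,4,5,7a-tetrahydro-2-benzofuran-1(3H)-one
Product: 10 (3aR,7aR)-3,3,7a-trimethyl-5-(3-methylbut-2-en-1-yl)-3a,4-dihydro-2-benzofuran-1,7(3H,7aH)-dione
Conditions: IBX (2.5 equiv), DMSO, 55 °C
Reagents that add atoms: none
Why: Dauben-type oxidative 1,3-transposition of a tertiary allylic alcohol with IBX (allylic shift of the iodine ester, then oxidation) moves the oxygen to C7 beside the quaternary carbon and leaves the prenyl group on the β-carbon of the new enone without creating a stereocentre.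

**Step 6**
Reactants: 10 (3aR,7aR)-3,3,7a-trimethyl-5-(3-methylbut-2-en-1-yl)-3a,4-dihydro-2-benzofuran-1,7(3H,7aH)-dione
Product: 11 (3aR,5R,6R,7aR)-5,6-epoxy-3,3,7a-trimethyl-5-(3-methylbut-2-en-1-yl)hexahydro-2-benzofuran-1,7-dione (oxirane oxygen cis to the 7a-methyl group)
Conditions: t-BuOOH (5.5 M in decane, 2 equiv), DBU (1.2 equiv), CH2Cl2, 0 °C to rt
Reagents that add atoms: tert-butyl hydroperoxide, CC(C)(C)OO
Why: Weitz–Scheffer nucleophilic epoxidation is chemoselective for the electron-poor enone over the prenyl alkene, and the peroxide anion adds axially to C5 trans to the C3a substituent (the 3,5-trans rule for 5-substituted cyclohexenones), so the oxirane lies on the face of the 7a-methyl group and C5 and C6 are set.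

**Step 7**
Reactants: 11 (3aR,5R,6R,7aR)-5,6-epoxy-3,3,7a-trimethyl-5-(3-methylbut-2-en-1-yl)hexahydro-2-benzofuran-1,7-dione
Product: 12 (3aR,5S,6aR)-3,3,6a-trimethyl-5-(3-methylbut-2-en-1-yl)-1,6-dioxohexahydro-1H-cyclopenta[c]furan-5-carbaldehyde
Conditions: BF3·OEt2 (0.5 equiv), CH2Cl2, −20 to 0 °C
Reagents that add atoms: none
Why: Lewis-acid epoxy-ketone to β-keto-aldehyde rearrangement (Meinwald-type 1,2-acyl shift, as in isophorone oxide giving 2-formyl-2,4,4-trimethylcyclopentanone), in which the tertiary C5–O bond ionises while the ring acyl carbon C7 shifts from C6 to C5 anti to the leaving oxygen, so the ring contracts with inversion at C5, C6 becomes the formyl group on the face of the 6a-methyl group and the prenyl group ends cis to the lactone, which is the spiro configuration of the target.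

**Step 8**
Reactants: 13 3-methylbutan-2-one
Product: 14 3-methyl-2-oxobutanal
Conditions: SeO2 (1.0 equiv), dioxane/H2O, reflux; distillation
Reagents that add atoms: selenium dioxide, O=[Se]=O
Why: Riley oxidation with SeO2 converts the methyl group of the methyl ketone into the aldehyde of the α-keto aldehyde, and no stereocentre is involved.

**Step 9**
Reactants: 12 (3aR,5S,6aR)-3,3,6a-trimethyl-5-(3-methylbut-2-en-1-yl)-1,6-dioxohexahydro-1H-cyclopenta[c]furan-5-carbaldehyde; 14 3-methyl-2-oxobutanal
Product: 16 (3aR,5S,5'S,6'S,6aR)-2'-hydroxy-3,3,6a-trimethyl-6'-(2-methylpropanoyl)-5'-(prop-1-en-2-yl)hexahydrospiro[cyclopenta[c]furan-5,3'-pyran]-1,6-dione (both C2' epimers), via open hydroxy aldehyde 15 (not isolated)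
Conditions: [Cu((S,S)-t-Bu-box)](SbF6)2 (10 mol %), 14 (3 equiv), CH2Cl2, 0 °C to rt
Reagents that add atoms: none
Why: Catalytic asymmetric carbonyl-ene reaction with a bis(oxazoline)–copper Lewis acid of the kind used for glyoxylates, in which the chelated keto aldehyde bonds through its aldehyde carbon to C2 of the prenyl group with hydrogen transfer from a methyl group to give the isopropenyl group, the catalyst fixes the (S)-carbinol, the chelated ene transition state with the aldehyde hydrogen between the alkene substituents gives the anti adduct and hence the (S)-allylic centre, and the δ-hydroxy aldehyde 15 closes to the six-membered lactol.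

**Step 10**
Reactants: 16 (3aR,5S,5'S,6'S,6aR)-2'-hydroxy-3,3,6a-trimethyl-6'-(2-methylpropanoyl)-5'-(prop-1-en-2-yl)hexahydrospiro[cyclopenta[c]furan-5,3'-pyran]-1,6-dione
Product: 17 (3aR,5R,5'S,6'S,6aR)-3,3,6a-trimethyl-6'-(2-methylpropanoyl)-5'-(prop-1-en-2-yl)tetrahydrospiro[cyclopenta[c]furan-5,3'-pyran]-1,2',6-trione (CNP0216954.2)
Conditions: TEMPO (10 mol %), PhI(OAc)2 (1.5 equiv), CH2Cl2, rt
Reagents that add atoms: none
Why: Oxoammonium (TEMPO) oxidation of the lactol to the δ-lactone under non-basic conditions leaves the epimerisable C6' centre and all other stereocentres untouched.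

**Compound list**
1 | benzonitrile | N#Cc1ccccc1 | starting material
2 | lithium 1-cyanocyclohexa-2,5-dien-1-ide | [Li+].N#C[C-]1C=CCC=C1 | intermediate
3 | 1-methylcyclohexa-2,5-diene-1-carbonitrile | CC1(C#N)C=CCC=C1 | intermediate
4 | 1-methyl-4-oxocyclohexa-2,5-diene-1-carbonitrile | CC1(C#N)C=CC(=O)C=C1 | intermediate
5 | potassium trifluoro(prop-1-en-2-yl)borate | [K+].CC(=C)[B-](F)(F)F | starting material
6 | (1S,6S)-1-methyl-4-oxo-6-(prop-1-en-2-yl)cyclohex-2-ene-1-carbonitrile | O=C1C[C@@H](C(C)=C)[C@@](C)(C#N)C=C1 | intermediate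
7 | (3aR,7aS)-3,3,7a-trimethyl-3a,4-dihydro-2-benzofuran-1,5(3H,7aH)-dione | O=C1C[C@H]2C(C)(C)OC(=O)[C@@]2(C)C=C1 | intermediate
8 | 1-chloro-3-methylbut-2-ene (prenyl chloride) | CC(C)=CCCl | starting material
9 | (3aR,7aS)-5-hydroxy-3,3,7a-trimethyl-5-(3-methylbut-2-en-1-yl)-3a,4,5,7a-tetrahydro-2-benzofuran-1(3H)-one (C5 epimers) | OC1(CC=C(C)C)C[C@H]2C(C)(C)OC(=O)[C@@]2(C)C=C1 | intermediate
10 | (3aR,7aR)-3,3,7a-trimethyl-5-(3-methylbut-2-en-1-yl)-3a,4-dihydro-2-benzofuran-1,7(3H,7aH)-dione | C1[C@H]2C(C)(C)OC(=O)[C@@]2(C)C(=O)C=C1CC=C(C)C | intermediate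
11 | (3aR,5R,6R,7aR)-5,6-epoxy-3,3,7a-trimethyl-5-(3-methylbut-2-en-1-yl)hexahydro-2-benzofuran-1,7-dione | C1[C@H]2C(C)(C)OC(=O)[C@@]2(C)C(=O)[C@@H]3O[C@]13CC=C(C)C | intermediate
12 | (3aR,5S,6aR)-3,3,6a-trimethyl-5-(3-methylbut-2-en-1-yl)-1,6-dioxohexahydro-1H-cyclopenta[c]furan-5-carbaldehyde | CC(C)=CC[C@@]1(C=O)C[C@H]2C(C)(C)OC(=O)[C@@]2(C)C1=O | intermediate
13 | 3-methylbutan-2-one | CC(C)C(C)=O | starting material
14 | 3-methyl-2-oxobutanal | CC(C)C(=O)C=O | intermediate
15 | (3aR,5S,6aR)-5-[(2S,3S)-3-hydroxy-5-methyl-4-oxo-2-(prop-1-en-2-yl)hexyl]-3,3,6a-trimethyl-1,6-dioxohexahydro-1H-cyclopenta[c]furan-5-carbaldehyde | C=C(C)[C@H](C[C@@]1(C=O)C[C@H]2C(C)(C)OC(=O)[C@@]2(C)C1=O)[C@H](O)C(=O)C(C)C | intermediate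
16 | (3aR,5S,5'S,6'S,6aR)-2'-hydroxy-3,3,6a-trimethyl-6'-(2-methylpropanoyl)-5'-(prop-1-en-2-yl)hexahydrospiro[cyclopenta[c]furan-5,3'-pyran]-1,6-dione (C2' epimers) | C=C(C)[C@@H]1C[C@]2(C[C@H]3C(C)(C)OC(=O)[C@@]3(C)C2=O)C(O)O[C@@H]1C(=O)C(C)C | intermediate
17 | (3aR,5R,5'S,6'S,6aR)-3,3,6a-trimethyl-6'-(2-methylpropanoyl)-5'-(prop-1-en-2-yl)tetrahydrospiro[cyclopenta[c]furan-5,3'-pyran]-1,2',6-trione | C=C(C)[C@@H]1C[C@]2(C[C@H]3C(C)(C)OC(=O)[C@@]3(C)C2=O)C(=O)O[C@@H]1C(=O)C(C)C | target

Total step count: 10. Longest linear sequence: 9 steps (steps 1–7, 9 and 10; step 8 is a one-step side branch).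

**Steps most likely to fail, each with a fallback**

Step 3. The rhodium catalyst must pick one enone arm of a γ-quaternary dienone and add on the nitrile face. The minor trans adduct cannot lactonise and, under prolonged acid, can isomerise through the isopropylidene alkene into the enantiomer of 7. Isolating 6 before the acid stage is the immediate remedy. The fallback sets out from 4 and returns at 7, and separates the enantio-determining event from the C–C bond formation. An ene-reductase of the old yellow enzyme family (NADPH with glucose dehydrogenase recycling; alternatively Cu(OAc)2, a chiral bisphosphine and a silane) reduces one enantiotopic arm of 4 to (S)-1-methyl-4-oxocyclohex-2-ene-1-carbonitrile F1. Isopropenylmagnesium bromide with catalytic CuBr·SMe2 then adds to the remaining enone anti to the methyl group to give (1S,2S)-1-methyl-4-oxo-2-(prop-1-en-2-yl)cyclohexane-1-carbonitrile F2. Aqueous H2SO4 closes the lactone to (3aR,7aS)-3,3,7a-trimethylhexahydro-2-benzofuran-1,5-dione F3. Kinetic enolisation away from the branched side (LiN(i-Pr)2, Me3SiCl) gives the silyl enol ether F4, and Saegusa–Ito dehydrogenation with Pd(OAc)2 in MeCN returns 7.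

Step 7. The tertiary cation next to a prenyl group may be captured by the alkene, a hydride shift may give the diosphenol, and a long-lived cation would erode the inversion at C5. The fallback sets out from 7 and returns at 12, and builds the quaternary carbon by two enolate reactions on the convex face instead. Tsuji–Wacker oxidation of the enone (Na2PdCl4 cat., t-BuOOH, AcOH/H2O) gives (3aR,7aR)-3,3,7a-trimethyltetrahydro-2-benzofuran-1,5,7(3H)-trione F5. Diazo transfer (4-acetamidobenzenesulfonyl azide, Et3N) gives the 6-diazo trione F6. Photochemical Wolff ring contraction in wet THF, in which the CH2 carbon migrates rather than the quaternary carbon bearing the lactone carbonyl, gives the β-keto acid F7, which loses CO2 on warming to the bicyclic ketone F8. LiN(i-Pr)2 and prenyl bromide give the 5-prenyl ketone F9. A second enolisation and monomeric formaldehyde, entering on the face of the 6a-methyl group, give the hydroxymethyl ketone F10, and Dess–Martin periodinane returns 12.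

Step 9. A trisubstituted alkene is a slow ene donor, 12 can itself chelate the copper catalyst, and the facial sense and anti preference are taken by analogy from glyoxylates. The enantiomeric ligand is the first remedy if the sense is reversed. The fallback sets out from 12 and ends at 17, and makes the ene step intramolecular. Aldol addition of the kinetic lithium enolate of 13 (LiN(i-Pr)2, −78 °C) to the aldehyde gives the β-hydroxy ketone F11. Excess Dess–Martin periodinane with pyridine oxidises it through the β-diketone F12 to the vicinal tricarbonyl compound F13. Its central carbonyl undergoes an intramolecular carbonyl-ene reaction with the prenyl group (rt or Mg(ClO4)2) to give the spiro hydroxy diketone F14. Catalytic Et3N then triggers the 1,2-acyl shift from carbon to oxygen (α-hydroxy β-diketone to α-acyloxy ketone), which expands the ring to the δ-lactone enolate; protonation anti to the isopropenyl group gives 17. The configuration at the isopropenyl carbon relative to the spiro centre in this fallback would have to be checked experimentally.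

Further compounds
F1 | step 3 | (S)-1-methyl-4-oxocyclohex-2-ene-1-carbonitrile | O=C1C=C[C@@](C)(C#N)CC1
F2 | step 3 | (1S,2S)-1-methyl-4-oxo-2-(prop-1-en-2-yl)cyclohexane-1-carbonitrile | O=C1C[C@@H](C(C)=C)[C@@](C)(C#N)CC1
F3 | step 3 | (3aR,7aS)-3,3,7a-trimethylhexahydro-2-benzofuran-1,5-dione | O=C1C[C@H]2C(C)(C)OC(=O)[C@@]2(C)CC1
F4 | step 3 | (3aR,7aS)-3,3,7a-trimethyl-5-(trimethylsilyloxy)-3a,4,7,7a-tetrahydro-2-benzofuran-1(3H)-one | C1[C@H]2C(C)(C)OC(=O)[C@@]2(C)CC=C1O[Si](C)(C)C
F5 | step 7 | (3aR,7aR)-3,3,7a-trimethyltetrahydro-2-benzofuran-1,5,7(3H)-trione | O=C1C[C@H]2C(C)(C)OC(=O)[C@@]2(C)C(=O)C1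
F6 | step 7 | (3aR,7aR)-6-diazo-3,3,7a-trimethyltetrahydro-2-benzofuran-1,5,7(3H)-trione | O=C1C[C@H]2C(C)(C)OC(=O)[C@@]2(C)C(=O)C1=[N+]=[N-]
F7 | step 7 | (3aR,6aR)-3,3,6a-trimethyl-1,6-dioxohexahydro-1H-cyclopenta[c]furan-5-carboxylic acid (C5 epimers) | OC(=O)C1C[C@H]2C(C)(C)OC(=O)[C@@]2(C)C1=O
F8 | step 7 | (3aR,6aR)-3,3,6a-trimethyltetrahydro-1H-cyclopenta[c]furan-1,6(6aH)-dione | C1C[C@H]2C(C)(C)OC(=O)[C@@]2(C)C1=O
F9 | step 7 | (3aR,6aR)-3,3,6a-trimethyl-5-(3-methylbut-2-en-1-yl)tetrahydro-1H-cyclopenta[c]furan-1,6(6aH)-dione (C5 epimers) | CC(C)=CCC1C[C@H]2C(C)(C)OC(=O)[C@@]2(C)C1=O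
F10 | step 7 | (3aR,5S,6aR)-5-(hydroxymethyl)-3,3,6a-trimethyl-5-(3-methylbut-2-en-1-yl)tetrahydro-1H-cyclopenta[c]furan-1,6(6aH)-dione | CC(C)=CC[C@@]1(CO)C[C@H]2C(C)(C)OC(=O)[C@@]2(C)C1=O
F11 | step 9 | (3aR,5S,6aR)-5-(1-hydroxy-4-methyl-3-oxopentyl)-3,3,6a-trimethyl-5-(3-methylbut-2-en-1-yl)tetrahydro-1H-cyclopenta[c]furan-1,6(6aH)-dione (carbinol epimers) | CC(C)=CC[C@@]1(C(O)CC(=O)C(C)C)C[C@H]2C(C)(C)OC(=O)[C@@]2(C)C1=O
F12 | step 9 | (3aR,5S,6aR)-3,3,6a-trimethyl-5-(4-methyl-3-oxopentanoyl)-5-(3-methylbut-2-en-1-yl)tetrahydro-1H-cyclopenta[c]furan-1,6(6aH)-dione | CC(C)=CC[C@@]1(C(=O)CC(=O)C(C)C)C[C@H]2C(C)(C)OC(=O)[C@@]2(C)C1=O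
F13 | step 9 | (3aR,5R,6aR)-3,3,6a-trimethyl-5-(4-methyl-2,3-dioxopentanoyl)-5-(3-methylbut-2-en-1-yl)tetrahydro-1H-cyclopenta[c]furan-1,6(6aH)-dione | CC(C)=CC[C@@]1(C(=O)C(=O)C(=O)C(C)C)C[C@H]2C(C)(C)OC(=O)[C@@]2(C)C1=O
F14 | step 9 | (3aR,6aR)-3'-hydroxy-3,3,6a-trimethyl-3'-(2-methylpropanoyl)-4'-(prop-1-en-2-yl)spiro[cyclopenta[c]furan-5,1'-cyclopentane]-1,2',6-trione (3'-hydroxyl cis to 4'-isopropenyl) | C=C(C)[C@@H]1C[C@]2(C[C@H]3C(C)(C)OC(=O)[C@@]3(C)C2=O)C(=O)[C@@]1(O)C(=O)C(C)C
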